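**Retrosynthetic overview**

1. Target 15 comes from stilbene 14 (alkene hydrogenation plus hydrogenolysis of four benzyl ethers), and 14 from the symmetric resorcinol stilbene 13 by one O-methylation.
2. The feature used: ring A carries oxygen at C1 and C3, hydrogen at C2, identical 4-oxybenzyl groups at C4 and C6, and the two-carbon bridge to ring B at C5. This is a 1,3,5-tricarbonyl chain folded in the stilbene manner and, apart from the O-methyl group, mirror-symmetric through C2 and C5.
3. Key disconnection: the ring-A bond C4–C5 (aldol of the benzyl-bearing terminal α-carbon onto the cinnamoyl ketone, then aromatization) leads back to the acyclic (E)-triketone 11. Ring A is the only ring formed; ring B and the three 4-oxyphenyl rings are bought.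
4. Triketone 11 comes from the dianion of symmetric diketone 4 and the ring-B cinnamoyl Weinreb amide 10. Diketone 4 comes from pentane-2,4-dione and two 4-(benzyloxy)benzyl chloride units; amide 10 from 2-bromo-5-hydroxybenzaldehyde by benzylation, Horner–Wadsworth–Emmons olefination and Negishi benzylation.

Key step: step 7

**Remarks on the chemistry**

- The chain of 11 is numbered from the alkene carbon on ring B (chain C1) to the benzylic CH2 at the far end (chain C9). Chain C3, C4, C5, C6, C7, C8 become ring-A C5, C6, C1, C2, C3, C4.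
- Triketone 11 is drawn in the triketo form. It will exist as enol tautomers, and chain C4 is configurationally labile, so it is used as that mixture.
- LDA is taken as the commercial solution.

**Route**

Step 1
Reactants: 1 pentane-2,4-dione; 2 1-(benzyloxy)-4-(chloromethyl)benzene
Product: 3 6-[4-(benzyloxy)phenyl]hexane-2,4-dione
Conditions: LDA (LiN(iPr)2, 2.1 equiv), THF, 0 °C; then 2 (0.95 equiv), 0 → 25 °C; 1 M HCl
Reagents that add atoms: none
Why: The β-diketone dianion reacts with the benzylic chloride only at its terminal, more basic carbon (γ-alkylation of a 1,3-diketone dianion, SN2), so the central carbon stays unsubstituted.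

Step 2
Reactants: 3 6-[4-(benzyloxy)phenyl]hexane-2,4-dione; 2 1-(benzyloxy)-4-(chloromethyl)benzene
Product: 4 1,7-bis[4-(benzyloxy)phenyl]heptane-3,5-dione
Conditions: LDA (LiN(iPr)2, 2.1 equiv), THF, −78 → 0 °C; then 2 (1.0 equiv), 0 → 25 °C; 1 M HCl
Reagents that add atoms: none
Why: The second deprotonation of the enolate of 3 should take place at the unhindered terminal methyl and not at the substituted C5 methylene, so a second γ-alkylation of the dianion gives the symmetric diketone.

Step 3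
Reactants: 5 2-bromo-5-hydroxybenzaldehyde
Product: 6 5-(benzyloxy)-2-bromobenzaldehyde
Conditions: BnBr, K2CO3, DMF, 25 °C
Reagents that add atoms: benzyl bromide, BrCc1ccccc1
Why: Williamson etherification of the phenoxide with a benzylic bromide is fast, and the aldehyde and aryl bromide are inert to K2CO3.

Step 4
Reactants: 6 5-(benzyloxy)-2-bromobenzaldehyde; 7 diethyl {2-[methoxy(methyl)amino]-2-oxoethyl}phosphonate
Product: 8 (E)-3-[5-(benzyloxy)-2-bromophenyl]-N-methoxy-N-methylprop-2-enamide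
Conditions: NaH, THF, 0 → 25 °C
Reagents that add atoms: none
Why: Horner–Wadsworth–Emmons olefination of an aromatic aldehyde with the stabilized amide phosphonate should give the E alkene with high selectivity through the thermodynamically preferred anti oxaphosphetane pathway.

Step 5
Reactants: 8 (E)-3-[5-(benzyloxy)-2-bromophenyl]-N-methoxy-N-methylprop-2-enamide; 2 1-(benzyloxy)-4-(chloromethyl)benzene
Product: 10 (E)-3-{5-(benzyloxy)-2-[4-(benzyloxy)benzyl]phenyl}-N-methoxy-N-methylprop-2-enamide, via [4-(benzyloxy)benzyl]zinc chloride 9 (not isolated)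
Conditions: 2, Zn dust, LiCl, THF, 25 °C; then 8, Pd(OAc)2 (2 mol %), SPhos (4 mol %), THF, 25 → 50 °C
Reagents that add atoms: none
Why: LiCl-assisted zinc insertion into the benzylic C–Cl bond gives 9, which has no β-hydrogen and tolerates the Weinreb amide and the alkene, and Negishi sp2–sp3 coupling with the aryl bromide installs the diarylmethane; the aldehyde was converted first because benzylic zinc reagents add to aldehydes.

Step 6
Reactants: 4 1,7-bis[4-(benzyloxy)phenyl]heptane-3,5-dione; 10 (E)-3-{5-(benzyloxy)-2-[4-(benzyloxy)benzyl]phenyl}-N-methoxy-N-methylprop-2-enamide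
Product: 11 (E)-4-[4-(benzyloxy)benzyl]-1-{5-(benzyloxy)-2-[4-(benzyloxy)benzyl]phenyl}-9-[4-(benzyloxy)phenyl]non-1-ene-3,5,7-trione
Conditions: 4 (1.5 equiv), LDA (LiN(iPr)2, 3.1 equiv), THF, 0 °C; then 10 (1.0 equiv), −78 → 0 °C; 1 M HCl to pH 4, 0 °C
Reagents that add atoms: none
Why: The dianion of 4 (central carbon and one terminal α-carbon, the two termini being equivalent) acylates at its terminal carbon by 1,2-addition to the Weinreb amide (C-acylation of a 1,3-diketone dianion), and the chelated tetrahedral lithium adduct holds until the quench, so neither over-addition nor proton transfer from the acidic triketone to unreacted dianion should occur.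

Step 7
Reactants: 11 (E)-4-[4-(benzyloxy)benzyl]-1-{5-(benzyloxy)-2-[4-(benzyloxy)benzyl]phenyl}-9-[4-(benzyloxy)phenyl]non-1-ene-3,5,7-trione
Product: 13 4,6-bis[4-(benzyloxy)benzyl]-5-[(E)-2-{5-(benzyloxy)-2-[4-(benzyloxy)benzyl]phenyl}ethenyl]benzene-1,3-diol, via cyclic aldol adduct 12 (not isolated)
Conditions: KOtBu (3.5 equiv), THF/t-BuOH (4:1), argon, 0 → 50 °C; then 1 M HCl, 0 °C
Reagents that add atoms: none
Why: With excess KOtBu the triketone rests as its bis-enolate at chain C4 and C6; a small equilibrium share of the tautomer protonated at C4 and deprotonated at chain C8 (the CH2 between the C7 ketone and the benzylic CH2) adds through C8 to the cinnamoyl carbonyl C3, adduct 12 loses water by E1cB across C3–C8, and the C5 and C7 carbonyls enolize to give ring A as its bis-phenoxide. The closest known reaction type is the base-induced aldol cyclization of acyclic 1,3,5-triketones and styryl triketo acids to resorcinols, the laboratory counterpart of the stilbene-synthase fold. Ring A closes in a 6-(enolendo)-exo-trig mode, because the C7=C8 enolate bond lies inside the new ring and the C3=O acceptor bond outside it. No stereocentre remains, since C3, C4 and C8 of 12 are flattened on aromatization and the E alkene is not touched. The step needs the C–C aldol to win over O-cyclization to a 4-pyranone, oxa-Michael addition at C1 and 6-endo Michael addition of C6 to C1; the regiochemistry is secured by the substrate, because chain C2 is a vinylic CH without an enolizable hydrogen, so C8 onto C3 is the only carbanion–carbonyl pairing that gives a six-membered ring. The strongly basic, non-nucleophilic medium keeps the C3–C5 unit enolized for most of the time (a poor Michael acceptor), the hetero- and carba-Michael adducts and hemiketals can revert, and only the aldol channel is made irreversible by aromatization.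

Step 8
Reactants: 13 4,6-bis[4-(benzyloxy)benzyl]-5-[(E)-2-{5-(benzyloxy)-2-[4-(benzyloxy)benzyl]phenyl}ethenyl]benzene-1,3-diol
Product: 14 2,4-bis[4-(benzyloxy)benzyl]-3-[(E)-2-{5-(benzyloxy)-2-[4-(benzyloxy)benzyl]phenyl}ethenyl]-5-methoxyphenol
Conditions: MeI (1.0 equiv), K2CO3 (1.0 equiv), acetone, 25 °C; unreacted 13 recycled
Reagents that add atoms: iodomethane, CI
Why: The two ring-A phenols are equivalent, so Williamson O-methylation with one equivalent of MeI can give only one mono-ether, which should be the main product and separable from recovered diol and the diether.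

Step 9
Reactants: 14 2,4-bis[4-(benzyloxy)benzyl]-3-[(E)-2-{5-(benzyloxy)-2-[4-(benzyloxy)benzyl]phenyl}ethenyl]-5-methoxyphenol
Product: 15 2,4-bis(4-hydroxybenzyl)-3-{2-[5-hydroxy-2-(4-hydroxybenzyl)phenyl]ethyl}-5-methoxyphenol (target, CNP0147493.0)
Conditions: H2 (1 atm), Pd/C (10% palladium on carbon), EtOAc/MeOH, 25 °C
Reagents that add atoms: none
Why: Catalytic hydrogenation saturates the disubstituted stilbene alkene and hydrogenolyses the four benzylic C–O bonds of the benzyl ethers in one operation, while the diarylmethane C–C bonds, the methyl ether and the arenes are stable under these mild conditions.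

**Compound list**

1 | pentane-2,4-dione | CC(=O)CC(C)=O | starting material
2 | 1-(benzyloxy)-4-(chloromethyl)benzene | ClCc1ccc(OCc2ccccc2)cc1 | starting material
3 | 6-[4-(benzyloxy)phenyl]hexane-2,4-dione | CC(=O)CC(=O)CCc1ccc(OCc2ccccc2)cc1 | intermediate
4 | 1,7-bis[4-(benzyloxy)phenyl]heptane-3,5-dione | O=C(CCc1ccc(OCc2ccccc2)cc1)CC(=O)CCc1ccc(OCc2ccccc2)cc1 | intermediate
5 | 2-bromo-5-hydroxybenzaldehyde | O=Cc1cc(O)ccc1Br | starting material
6 | 5-(benzyloxy)-2-bromobenzaldehyde | O=Cc1cc(OCc2ccccc2)ccc1Br | intermediate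
7 | diethyl {2-[methoxy(methyl)amino]-2-oxoethyl}phosphonate | CCOP(=O)(OCC)CC(=O)N(C)OC | starting material
8 | (E)-3-[5-(benzyloxy)-2-bromophenyl]-N-methoxy-N-methylprop-2-enamide | CON(C)C(=O)/C=C/c1cc(OCc2ccccc2)ccc1Br | intermediate
9 | [4-(benzyloxy)benzyl]zinc chloride | Cl[Zn]Cc1ccc(OCc2ccccc2)cc1 | intermediate
10 | (E)-3-{5-(benzyloxy)-2-[4-(benzyloxy)benzyl]phenyl}-N-methoxy-N-methylprop-2-enamide | CON(C)C(=O)/C=C/c1cc(OCc2ccccc2)ccc1Cc1ccc(OCc2ccccc2)cc1 | intermediate
11 | (E)-4-[4-(benzyloxy)benzyl]-1-{5-(benzyloxy)-2-[4-(benzyloxy)benzyl]phenyl}-9-[4-(benzyloxy)phenyl]non-1-ene-3,5,7-trione (tautomer mixture, labile at C4) | O=C(CCc1ccc(OCc2ccccc2)cc1)CC(=O)C(Cc1ccc(OCc2ccccc2)cc1)C(=O)/C=C/c1cc(OCc2ccccc2)ccc1Cc1ccc(OCc2ccccc2)cc1 | intermediate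
12 | 4,6-bis[4-(benzyloxy)benzyl]-5-hydroxy-5-[(E)-2-{5-(benzyloxy)-2-[4-(benzyloxy)benzyl]phenyl}ethenyl]cyclohexane-1,3-dione (diastereomer mixture) | O=C1CC(=O)C(Cc2ccc(OCc3ccccc3)cc2)C(O)(/C=C/c2cc(OCc3ccccc3)ccc2Cc2ccc(OCc3ccccc3)cc2)C1Cc1ccc(OCc2ccccc2)cc1 | intermediate
13 | 4,6-bis[4-(benzyloxy)benzyl]-5-[(E)-2-{5-(benzyloxy)-2-[4-(benzyloxy)benzyl]phenyl}ethenyl]benzene-1,3-diol | Oc1cc(O)c(Cc2ccc(OCc3ccccc3)cc2)c(/C=C/c2cc(OCc3ccccc3)ccc2Cc2ccc(OCc3ccccc3)cc2)c1Cc1ccc(OCc2ccccc2)cc1 | intermediate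
14 | 2,4-bis[4-(benzyloxy)benzyl]-3-[(E)-2-{5-(benzyloxy)-2-[4-(benzyloxy)benzyl]phenyl}ethenyl]-5-methoxyphenol | COc1cc(O)c(Cc2ccc(OCc3ccccc3)cc2)c(/C=C/c2cc(OCc3ccccc3)ccc2Cc2ccc(OCc3ccccc3)cc2)c1Cc1ccc(OCc2ccccc2)cc1 | intermediate
15 | 2,4-bis(4-hydroxybenzyl)-3-{2-[5-hydroxy-2-(4-hydroxybenzyl)phenyl]ethyl}-5-methoxyphenol | COc1cc(O)c(Cc2ccc(O)cc2)c(CCc2cc(O)ccc2Cc2ccc(O)cc2)c1Cc1ccc(O)cc1 | target

**Step count**

Total: 9 steps. Longest linear sequence: 7 steps (steps 3, 4, 5, 6, 7, 8, 9, from 2-bromo-5-hydroxybenzaldehyde 5).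

**Steps most likely to fail**

1. Step 7 (aldol cyclization and aromatization). Deprotonation at chain C8 may be too slow compared with conjugate addition of the C6 carbanion or the C5 enolate oxygen to the styryl carbon C1, or with hemiketalization to a 4-pyranone, so that the triketone is drained into non-aromatic cyclic products or degraded.
Fallback, setting out from 3 and 10 and coming back at 15: the nucleophilic carbon is activated by a second carbonyl group, which is reduced to the benzylic CH2 at the end.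
 - The dianion of 3 (LDA, 3.2 equiv, THF, 0 °C) would be aroylated at its terminal methyl with methyl 4-(benzyloxy)benzoate (COC(=O)c1ccc(OCc2ccccc2)cc1) to give 1,7-bis[4-(benzyloxy)phenyl]heptane-1,3,5-trione F1.
 - The trianion of F1 (LDA, 3.3 equiv) would be acylated at its terminal C6 by 10 to give (E)-6-[4-(benzyloxy)benzyl]-1-[4-(benzyloxy)phenyl]-9-{5-(benzyloxy)-2-[4-(benzyloxy)benzyl]phenyl}non-8-ene-1,3,5,7-tetrone F2.
 - In F2 the carbon that must attack the cinnamoyl ketone lies between two carbonyls, so mild base (K2CO3 or dilute KOH, MeOH/THF, 25 °C) should bring about the well-known tetraketone-to-acylresorcinol aldol. The product would be [3-[4-(benzyloxy)benzyl]-2-[(E)-2-{5-(benzyloxy)-2-[4-(benzyloxy)benzyl]phenyl}ethenyl]-4,6-dihydroxyphenyl][4-(benzyloxy)phenyl]methanone F3.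
 - MeI/K2CO3 in acetone should methylate only the phenol that is not hydrogen-bonded to the ketone, giving the 6-hydroxy-4-methoxy benzophenone F4.
 - LiAlH4 in THF would reduce the diaryl ketone to the racemic benzhydrol F5.
 - H2 with Pd/C would saturate the alkene, remove the four benzyl ethers and hydrogenolyse the doubly benzylic C–OH to CH2. The former aroyl group thereby becomes the second 4-hydroxybenzyl group, which gives 15.

2. Step 6 (dianion acylation). The dianion may add in conjugate fashion to the alkene carbon of the enamide instead of the amide carbonyl, or the acylation of the weakly electrophilic Weinreb amide may stall.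
Fallback, setting out from 10 and 4 and coming back at 11:
 - iBu2AlH (DIBAL-H) in THF at −78 °C would reduce 10 to (E)-3-{5-(benzyloxy)-2-[4-(benzyloxy)benzyl]phenyl}prop-2-enal F6.
 - The dianion of 4 should add 1,2 to this enal at −78 °C (kinetic aldol addition). The product would be (E)-6-[4-(benzyloxy)benzyl]-7-hydroxy-1-[4-(benzyloxy)phenyl]-9-{5-(benzyloxy)-2-[4-(benzyloxy)benzyl]phenyl}non-8-ene-3,5-dione F7, as a diastereomer mixture.
 - MnO2 in CH2Cl2 would oxidize the allylic alcohol of F7 selectively to the enone, which is 11.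

3. Step 8 (mono-O-methylation). The second phenol may be methylated at a rate similar to the first, leaving a statistical mixture of diol, mono-ether and diether.
Fallback, setting out from 13 and coming back at 15:
 - Exhaustive methylation (excess MeI, K2CO3, DMF) would give 1,5-bis[4-(benzyloxy)benzyl]-6-[(E)-2-{5-(benzyloxy)-2-[4-(benzyloxy)benzyl]phenyl}ethenyl]-2,4-dimethoxybenzene F8.
 - H2 with Pd/C would give the tetraphenol 4-(4-hydroxybenzyl)-3-{2-[2,6-bis(4-hydroxybenzyl)-3,5-dimethoxyphenyl]ethyl}phenol F9.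
 - NaSEt (excess) in DMF at 130 °C would remove one methyl group by SN2 at carbon. The ring-A phenoxide formed makes the second aryloxide a much poorer leaving group, so cleavage should stop at the mono-ether 15.

**Further compounds**

F1 | step 7 | 1,7-bis[4-(benzyloxy)phenyl]heptane-1,3,5-trione | O=C(CC(=O)CC(=O)CCc1ccc(OCc2ccccc2)cc1)c1ccc(OCc2ccccc2)cc1
F2 | step 7 | (E)-6-[4-(benzyloxy)benzyl]-1-[4-(benzyloxy)phenyl]-9-{5-(benzyloxy)-2-[4-(benzyloxy)benzyl]phenyl}non-8-ene-1,3,5,7-tetrone | O=C(CC(=O)CC(=O)C(Cc1ccc(OCc2ccccc2)cc1)C(=O)/C=C/c1cc(OCc2ccccc2)ccc1Cc1ccc(OCc2ccccc2)cc1)c1ccc(OCc2ccccc2)cc1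
F3 | step 7 | [3-[4-(benzyloxy)benzyl]-2-[(E)-2-{5-(benzyloxy)-2-[4-(benzyloxy)benzyl]phenyl}ethenyl]-4,6-dihydroxyphenyl][4-(benzyloxy)phenyl]methanone | O=C(c1ccc(OCc2ccccc2)cc1)c1c(O)cc(O)c(Cc2ccc(OCc3ccccc3)cc2)c1/C=C/c1cc(OCc2ccccc2)ccc1Cc1ccc(OCc2ccccc2)cc1
F4 | step 7 | [3-[4-(benzyloxy)benzyl]-2-[(E)-2-{5-(benzyloxy)-2-[4-(benzyloxy)benzyl]phenyl}ethenyl]-6-hydroxy-4-methoxyphenyl][4-(benzyloxy)phenyl]methanone | O=C(c1ccc(OCc2ccccc2)cc1)c1c(O)cc(OC)c(Cc2ccc(OCc3ccccc3)cc2)c1/C=C/c1cc(OCc2ccccc2)ccc1Cc1ccc(OCc2ccccc2)cc1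
F5 | step 7 | 3-[4-(benzyloxy)benzyl]-2-[(E)-2-{5-(benzyloxy)-2-[4-(benzyloxy)benzyl]phenyl}ethenyl]-6-{[4-(benzyloxy)phenyl](hydroxy)methyl}-5-methoxy... written as the phenol: 4-[4-(benzyloxy)benzyl]-3-[(E)-2-{5-(benzyloxy)-2-[4-(benzyloxy)benzyl]phenyl}ethenyl]-2-{[4-(benzyloxy)phenyl](hydroxy)methyl}-5-methoxyphenol (racemic) | OC(c1ccc(OCc2ccccc2)cc1)c1c(O)cc(OC)c(Cc2ccc(OCc3ccccc3)cc2)c1/C=C/c1cc(OCc2ccccc2)ccc1Cc1ccc(OCc2ccccc2)cc1
F6 | step 6 | (E)-3-{5-(benzyloxy)-2-[4-(benzyloxy)benzyl]phenyl}prop-2-enal | O=C/C=C/c1cc(OCc2ccccc2)ccc1Cc1ccc(OCc2ccccc2)cc1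
F7 | step 6 | (E)-6-[4-(benzyloxy)benzyl]-7-hydroxy-1-[4-(benzyloxy)phenyl]-9-{5-(benzyloxy)-2-[4-(benzyloxy)benzyl]phenyl}non-8-ene-3,5-dione (diastereomer mixture) | O=C(CCc1ccc(OCc2ccccc2)cc1)CC(=O)C(Cc1ccc(OCc2ccccc2)cc1)C(O)/C=C/c1cc(OCc2ccccc2)ccc1Cc1ccc(OCc2ccccc2)cc1
F8 | step 8 | 1,5-bis[4-(benzyloxy)benzyl]-6-[(E)-2-{5-(benzyloxy)-2-[4-(benzyloxy)benzyl]phenyl}ethenyl]-2,4-dimethoxybenzene | COc1cc(OC)c(Cc2ccc(OCc3ccccc3)cc2)c(/C=C/c2cc(OCc3ccccc3)ccc2Cc2ccc(OCc3ccccc3)cc2)c1Cc1ccc(OCc2ccccc2)cc1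
F9 | step 8 | 4-(4-hydroxybenzyl)-3-{2-[2,6-bis(4-hydroxybenzyl)-3,5-dimethoxyphenyl]ethyl}phenol | COc1cc(OC)c(Cc2ccc(O)cc2)c(CCc2cc(O)ccc2Cc2ccc(O)cc2)c1Cc1ccc(O)cc1
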